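## Retrosynthetic overview

1. The target is a trans-fused bicyclo[8.2.0]dodecane (ring carbons C1–C12: C1 quaternary with CH3, C4 acrylate, C6 prenyl, C7 exocyclic CH2, C12 isopropenyl). Acrylate, exo-methylene and isopropenyl are traced back to a C4 acetyl ketal, a C7 enol triflate and a C12 ester.
2. The ten-membered ring is opened at C7–C8: intramolecular B-alkyl Suzuki–Miyaura coupling of a C9=C8 vinyl group on the four-membered ring with the C7 enol triflate.
3. The cyclobutane C1–C10–C11–C12 is not made by [2+2] but by Wolff ring contraction of a 5-diazo-2,2,3-trisubstituted cyclopentanone. The extruded carbonyl carbon becomes the C12 ester and later the isopropenyl carbon.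
4. That cyclopentanone comes from 2-methylcyclopent-2-enone: asymmetric vinyl 1,4-addition sets C10, then the enolate is alkylated at the quaternary carbon C1 with a C2–C7 iodide (convergent union, C1 trans to C10).
5. The C2–C7 iodide comes from (R)-carvone: carvone C5 is C4, trans prenyl-copper addition sets C6, and oxidative cleavage of the carvone C1–C2 bond unzips the ring into C2 (ester) and C7 (methyl ketone). Ring order: cyclopentanone (bought), cyclobutane (step 12), cyclodecane (step 13).

Key step: step 12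

Remark: the Why lines use the target ring numbering C1–C12. The CIP letter at C4 changes between intermediates only because neighbour priorities change. The sense of induction of the ligand in step 9 is assumed to be assignable, and the enantiomer that gives the 3S adduct is used.

## Route

Step 1
Reactants: 1 (R)-(−)-carvone
Product: 3 (5R)-5-acetyl-2-methylcyclohex-2-en-1-one, via secondary ozonide 2 (not isolated)
Conditions: O3, CH2Cl2, −78 °C (Sudan III end point); then Me2S, −78 °C → rt
Reagents that add atoms: ozone, [O-][O+]=O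
Why: Chemoselective ozonolysis, because the electron-rich 1,1-disubstituted isopropenyl alkene reacts with ozone much faster than the electron-poor enone C=C, so only the side chain is cut to the methyl ketone that later becomes the acrylate, while the stereocentre (future C4) comes from the chiral pool.

Step 2
Reactants: 3 (5R)-5-acetyl-2-methylcyclohex-2-en-1-one
Product: 4 (5R)-2-methyl-5-(2-methyl-1,3-dioxolan-2-yl)cyclohex-2-en-1-one
Conditions: TMSOCH2CH2OTMS, TMSOTf (5 mol %), CH2Cl2, −78 → −20 °C
Reagents that add atoms: 1,2-bis(trimethylsilyloxy)ethane, C[Si](C)(C)OCCO[Si](C)(C)C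
Why: Silyl-triflate-catalysed ketalization with the bis-silyl glycol should take the saturated ketone and leave the less electrophilic enone, and at low temperature without protic acid it should not enolize toward the only stereocentre.

Step 3
Reactants: 4 (5R)-2-methyl-5-(2-methyl-1,3-dioxolan-2-yl)cyclohex-2-en-1-one
Product: 5 trimethyl{[(3R,5R)-2-methyl-3-(3-methylbut-2-en-1-yl)-5-(2-methyl-1,3-dioxolan-2-yl)cyclohex-1-en-1-yl]oxy}silane
Conditions: prenylMgCl, CuBr·SMe2, TMSCl, THF, −78 °C; Et3N/pentane work-up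
Reagents that add atoms: prenylmagnesium chloride, CC(C)=CC[Mg]Cl; chlorotrimethylsilane, C[Si](C)(C)Cl
Why: Copper-mediated, TMSCl-accelerated conjugate addition of an allylic Grignard reagent should deliver the prenyl group through its unsubstituted carbon and anti to the C5 substituent (the usual trans course for carvone-type enones), which sets C6, and it stores the enolate regiospecifically as the silyl enol ether.

Step 4
Reactants: 5 trimethyl{[(3R,5R)-2-methyl-3-(3-methylbut-2-en-1-yl)-5-(2-methyl-1,3-dioxolan-2-yl)cyclohex-1-en-1-yl]oxy}silane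
Product: 7 (3R,5R)-2-hydroxy-2-methyl-3-(3-methylbut-2-en-1-yl)-5-(2-methyl-1,3-dioxolan-2-yl)cyclohexan-1-one (C2 epimers), via lithium enolate 6 (not isolated)
Conditions: MeLi, THF, 0 °C; then (camphorsulfonyl)oxaziridine, −78 → 0 °C
Reagents that add atoms: (camphorsulfonyl)oxaziridine, CC1(C)C2CCC13CS(=O)(=O)N4OC34C2
Why: MeLi releases the regiodefined tetrasubstituted lithium enolate, and its α-hydroxylation by the N-sulfonyloxaziridine (enolate oxidation) leaves the prenyl alkene untouched; the new carbinol centre is destroyed in step 5, so its configuration does not matter.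

Step 5
Reactants: 7 (3R,5R)-2-hydroxy-2-methyl-3-(3-methylbut-2-en-1-yl)-5-(2-methyl-1,3-dioxolan-2-yl)cyclohexan-1-one
Product: 8 methyl (3R,5R)-5-acetyl-8-methyl-3-(2-methyl-1,3-dioxolan-2-yl)non-7-enoate
Conditions: Pb(OAc)4, MeOH/benzene (1:1), 0 °C
Reagents that add atoms: methanol, CO
Why: Lead tetraacetate cleavage of the tertiary α-ketol in methanol (glycol-type cleavage of the hemiketal) cuts the old carvone C1–C2 bond and should give the methyl ester (future C2) and the methyl ketone (future C7) without touching alkene or ketal.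

Step 6
Reactants: 8 methyl (3R,5R)-5-acetyl-8-methyl-3-(2-methyl-1,3-dioxolan-2-yl)non-7-enoate
Product: 10 methyl (3R,5R)-8-methyl-3-(2-methyl-1,3-dioxolan-2-yl)-5-[1-(trifluoromethanesulfonyloxy)ethenyl]non-7-enoate, via lithium enolate 9 (not isolated)
Conditions: LDA, THF, −78 °C (ketone added to base); then PhNTf2, −78 → 0 °C
Reagents that add atoms: N-phenylbis(trifluoromethanesulfonimide), O=S(=O)(N(c1ccccc1)S(=O)(=O)C(F)(F)F)C(F)(F)F
Why: Kinetic deprotonation of the methyl ketone at CH3 (faster than at the tertiary α-CH or the ester α-CH2) and O-triflation give the 1,1-disubstituted enol triflate, which removes the epimerizable position next to C6 and carries the future exocyclic methylene carbon.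

Step 7
Reactants: 10 methyl (3R,5R)-8-methyl-3-(2-methyl-1,3-dioxolan-2-yl)-5-[1-(trifluoromethanesulfonyloxy)ethenyl]non-7-enoate
Product: 11 1-[(5R,7R)-9-hydroxy-2-methyl-7-(2-methyl-1,3-dioxolan-2-yl)non-2-en-5-yl]ethenyl trifluoromethanesulfonate
Conditions: DIBAL-H (2.5 equiv), CH2Cl2, −78 → −40 °C; Rochelle salt work-up
Reagents that add atoms: none
Why: DIBAL-H reduction of the ester to the primary alcohol, with enol triflate, dioxolane and alkene inert to the hydride at low temperature.

Step 8
Reactants: 11 1-[(5R,7R)-9-hydroxy-2-methyl-7-(2-methyl-1,3-dioxolan-2-yl)non-2-en-5-yl]ethenyl trifluoromethanesulfonate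
Product: 12 1-[(5R,7R)-9-iodo-2-methyl-7-(2-methyl-1,3-dioxolan-2-yl)non-2-en-5-yl]ethenyl trifluoromethanesulfonate
Conditions: I2, PPh3, imidazole, CH2Cl2, 0 °C
Reagents that add atoms: iodine, II
Why: Appel-type iodination of the primary alcohol gives the unbranched primary iodide needed for enolate alkylation, and the imidazole buffer protects the ketal.

Step 9
Reactants: 13 2-methylcyclopent-2-en-1-one
Product: 15 {[(3S)-3-ethenyl-2-methylcyclopent-1-en-1-yl]oxy}trimethylsilane, via dimethylaluminium enolate 14 (not isolated)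
Conditions: Me2Al(CH=CH2) [from vinylMgBr + Me2AlCl, Et2O, 0 °C], CuTC (5 mol %), chiral phosphoramidite ligand (10 mol %), Et2O, −30 °C; then TMSOTf, −30 → 0 °C
Reagents that add atoms: vinylmagnesium bromide, C=C[Mg]Br; trimethylsilyl trifluoromethanesulfonate, C[Si](C)(C)OS(=O)(=O)C(F)(F)F
Why: Copper-catalysed asymmetric conjugate addition of an alkenylalane to an α-substituted cyclic enone, in which the ligand selects the enone face (sets C10), the alkenyl group transfers in preference to methyl, and O-silylation stores the regiodefined tetrasubstituted enolate.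

Step 10
Reactants: 15 {[(3S)-3-ethenyl-2-methylcyclopent-1-en-1-yl]oxy}trimethylsilane; 12 1-[(5R,7R)-9-iodo-2-methyl-7-(2-methyl-1,3-dioxolan-2-yl)non-2-en-5-yl]ethenyl trifluoromethanesulfonate
Product: 17 1-[(5R,7S)-9-[(1S,2S)-2-ethenyl-1-methyl-5-oxocyclopentyl]-2-methyl-7-(2-methyl-1,3-dioxolan-2-yl)non-2-en-5-yl]ethenyl trifluoromethanesulfonate, via lithium enolate 16 (not isolated)
Conditions: 15 (1.3 equiv), MeLi, THF, 0 °C; then 12, DMPU, −40 → 0 °C
Reagents that add atoms: none
Why: The lithium enolate released from the silyl enol ether is C-alkylated by the primary iodide on the face anti to the neighbouring vinyl group (enolate alkylation of a 2-methyl-3-substituted cyclopentanone enolate), which joins the two fragments at the quaternary carbon C1 and sets it trans to C10.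

Step 11
Reactants: 17 1-[(5R,7S)-9-[(1S,2S)-2-ethenyl-1-methyl-5-oxocyclopentyl]-2-methyl-7-(2-methyl-1,3-dioxolan-2-yl)non-2-en-5-yl]ethenyl trifluoromethanesulfonate
Product: 20 1-[(5R,7S)-9-[(1S,2S)-4-diazo-2-ethenyl-1-methyl-5-oxocyclopentyl]-2-methyl-7-(2-methyl-1,3-dioxolan-2-yl)non-2-en-5-yl]ethenyl trifluoromethanesulfonate, via lithium enolate 18 (not isolated), via trifluoroacetyl ketone 19 (not isolated)
Conditions: LiHMDS, THF, −78 °C; CF3CO2CH2CF3; then MsN3, Et3N, H2O, MeCN, rt
Reagents that add atoms: methanesulfonyl azide, CS(=O)(=O)N=[N+]=[N-]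
Why: Detrifluoroacetylative diazo transfer is regiochemically unambiguous here because the other α-carbon is quaternary, so only the methylene that becomes C12 can be acylated and diazotized.

Step 12
Reactants: 20 1-[(5R,7S)-9-[(1S,2S)-4-diazo-2-ethenyl-1-methyl-5-oxocyclopentyl]-2-methyl-7-(2-methyl-1,3-dioxolan-2-yl)non-2-en-5-yl]ethenyl trifluoromethanesulfonate
Product: 22 methyl (1S,2S,3S)-3-ethenyl-2-methyl-2-[(3S,5R)-8-methyl-3-(2-methyl-1,3-dioxolan-2-yl)-5-[1-(trifluoromethanesulfonyloxy)ethenyl]non-7-en-1-yl]cyclobutane-1-carboxylate, via ketene 21 (not isolated)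
Conditions: hν (365 nm), MeOH, 0 °C
Reagents that add atoms: methanol, CO
Why: Irradiation expels N2 from the s-Z-locked cyclic α-diazo ketone with a concerted 1,2-shift of the quaternary carbon (C1) from the carbonyl carbon to the diazo carbon (C12), and methanol captures the resulting ketene 21 as the methyl ester (Wolff rearrangement). The closest known reaction type is the photochemical ring contraction of 2-diazocyclopentanones whose other α-carbon is a methyl-bearing quaternary centre, as used for D-nor steroids and other cyclobutanecarboxylates. The cyclobutane C1–C10–C11–C12 is closed by this migration inside the existing five-membered ring (ring contraction, new C1–C12 bond), and the extruded carbonyl carbon becomes the ester that later gives the isopropenyl group. C1 migrates with retention, so the trans relation of the chains at C1 and C10 from steps 9 and 10 is carried over unchanged. C12 is set when the ester enol is protonated on the face anti to the pseudo-axial C1 methyl group, which should place CO2Me pseudo-equatorial and cis to that methyl, and this is also expected to be the more stable epimer. The step needs ketene formation to outrun carbene chemistry at the vinyl, prenyl and enol triflate groups, which the concerted photochemical path of a cyclic diazo ketone in methanol should secure.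

Step 13
Reactants: 22 methyl (1S,2S,3S)-3-ethenyl-2-methyl-2-[(3S,5R)-8-methyl-3-(2-methyl-1,3-dioxolan-2-yl)-5-[1-(trifluoromethanesulfonyloxy)ethenyl]non-7-en-1-yl]cyclobutane-1-carboxylate
Product: 24 methyl (1R,5R,7S,10S,11S)-10-methyl-4-methylidene-5-(3-methylbut-2-en-1-yl)-7-(2-methyl-1,3-dioxolan-2-yl)bicyclo[8.2.0]dodecane-11-carboxylate, via B-alkyl-9-BBN 23 (not isolated)
Conditions: 9-BBN-H (1.5 equiv), THF, rt; then slow addition to PdCl2(dppf) (15 mol %), AsPh3, Cs2CO3, DMF/THF/H2O, 50 °C (final 2 mM)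
Reagents that add atoms: none
Why: 9-BBN should hydroborate only the monosubstituted vinyl group (the trisubstituted prenyl alkene, the enol triflate and the ester react far more slowly), and the primary alkylborane then couples intramolecularly with the enol triflate under high dilution (B-alkyl Suzuki–Miyaura macrocyclization), closing the ten-membered ring at C7–C8 and forming the exocyclic methylene directly.

Step 14
Reactants: 24 methyl (1R,5R,7S,10S,11S)-10-methyl-4-methylidene-5-(3-methylbut-2-en-1-yl)-7-(2-methyl-1,3-dioxolan-2-yl)bicyclo[8.2.0]dodecane-11-carboxylate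
Product: 26 1-[(1R,5R,7S,10S,11S)-10-methyl-4-methylidene-5-(3-methylbut-2-en-1-yl)-7-(2-methyl-1,3-dioxolan-2-yl)bicyclo[8.2.0]dodecan-11-yl]ethan-1-one, via lithium silyl enolate 25 (not isolated)
Conditions: TMSCH2Li (2.5 equiv), THF/pentane, −20 °C → rt; then MeOH, rt
Reagents that add atoms: (trimethylsilyl)methyllithium, [Li]C[Si](C)(C)C
Why: Addition of (trimethylsilyl)methyllithium to the ester stops at the ketone stage because the α-silyl ketone is deprotonated in the flask, and methanolysis then removes silicon to give the methyl ketone in one operation (ester to methyl ketone), with ketal and alkenes inert.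

Step 15
Reactants: 26 1-[(1R,5R,7S,10S,11S)-10-methyl-4-methylidene-5-(3-methylbut-2-en-1-yl)-7-(2-methyl-1,3-dioxolan-2-yl)bicyclo[8.2.0]dodecan-11-yl]ethan-1-one
Product: 27 2-methyl-2-[(1S,4S,6R,10R,12R)-1-methyl-7-methylidene-6-(3-methylbut-2-en-1-yl)-12-(prop-1-en-2-yl)bicyclo[8.2.0]dodecan-4-yl]-1,3-dioxolane
Conditions: Ph3PCH3Br, KOtBu, THF, 0 °C → rt
Reagents that add atoms: methyltriphenylphosphonium bromide, C[P+](c1ccccc1)(c1ccccc1)c1ccccc1.[Br-]
Why: Wittig methylenation of the cyclobutyl methyl ketone gives the isopropenyl group, and since the acetyl group already sits in the pseudo-equatorial position cis to the C1 methyl, reversible enolization by the ylide should not change C12.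

Step 16
Reactants: 27 2-methyl-2-[(1S,4S,6R,10R,12R)-1-methyl-7-methylidene-6-(3-methylbut-2-en-1-yl)-12-(prop-1-en-2-yl)bicyclo[8.2.0]dodecan-4-yl]-1,3-dioxolane
Product: 28 1-[(1S,4S,6R,10R,12R)-1-methyl-7-methylidene-6-(3-methylbut-2-en-1-yl)-12-(prop-1-en-2-yl)bicyclo[8.2.0]dodecan-4-yl]ethan-1-one
Conditions: PPTS, acetone/H2O (9:1), 50 °C
Reagents that add atoms: water, O
Why: Mild acid hydrolysis of the dioxolane frees the C4 methyl ketone, and PPTS is too weak an acid to protonate the 1,1-disubstituted alkenes or to enolize the ketone toward C4 at a useful rate.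

Step 17
Reactants: 28 1-[(1S,4S,6R,10R,12R)-1-methyl-7-methylidene-6-(3-methylbut-2-en-1-yl)-12-(prop-1-en-2-yl)bicyclo[8.2.0]dodecan-4-yl]ethan-1-one
Product: 30 1-[(1S,4S,6R,10R,12R)-1-methyl-7-methylidene-6-(3-methylbut-2-en-1-yl)-12-(prop-1-en-2-yl)bicyclo[8.2.0]dodecan-4-yl]ethenyl trifluoromethanesulfonate, via lithium enolate 29 (not isolated)
Conditions: LDA, THF, −78 °C; then PhNTf2, −78 → 0 °C
Reagents that add atoms: N-phenylbis(trifluoromethanesulfonimide), O=S(=O)(N(c1ccccc1)S(=O)(=O)C(F)(F)F)C(F)(F)F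
Why: Kinetic enolization at the methyl group and O-triflation, as in step 6, should give the enol triflate without deprotonating the ring methine C4, so its configuration is kept.

Step 18
Reactants: 30 1-[(1S,4S,6R,10R,12R)-1-methyl-7-methylidene-6-(3-methylbut-2-en-1-yl)-12-(prop-1-en-2-yl)bicyclo[8.2.0]dodecan-4-yl]ethenyl trifluoromethanesulfonate
Product: 31 methyl 2-[(1S,4S,6R,10R,12R)-1-methyl-7-methylidene-6-(3-methylbut-2-en-1-yl)-12-(prop-1-en-2-yl)bicyclo[8.2.0]dodecan-4-yl]prop-2-enoate (CNP0314186.1)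
Conditions: Pd(OAc)2 (10 mol %), dppp (10 mol %), CO (1 atm), MeOH, Et3N, DMF, 50 °C
Reagents that add atoms: carbon monoxide, [C-]#[O+]; methanol, CO
Why: Palladium-catalysed methoxycarbonylation of the enol triflate (oxidative addition, CO insertion, methanolysis) gives the α-substituted methyl acrylate in the last step, so the Michael acceptor never meets the organometallic or basic reagents of the route.

## Compound list

1 | (R)-(−)-carvone, (5R)-2-methyl-5-(prop-1-en-2-yl)cyclohex-2-en-1-one | CC1=CC[C@H](CC1=O)C(C)=C | starting material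
2 | 3-methyl-3-[(1R)-4-methyl-5-oxocyclohex-3-en-1-yl]-1,2,4-trioxolane (secondary ozonide) | CC1=CC[C@H](CC1=O)C2(C)OCOO2 | intermediate
3 | (5R)-5-acetyl-2-methylcyclohex-2-en-1-one | CC1=CC[C@H](CC1=O)C(C)=O | intermediate
4 | (5R)-2-methyl-5-(2-methyl-1,3-dioxolan-2-yl)cyclohex-2-en-1-one | CC1=CC[C@H](CC1=O)C2(C)OCCO2 | intermediate
5 | trimethyl{[(3R,5R)-2-methyl-3-(3-methylbut-2-en-1-yl)-5-(2-methyl-1,3-dioxolan-2-yl)cyclohex-1-en-1-yl]oxy}silane | C1[C@H](C2(C)OCCO2)C[C@H](C(C)=C1O[Si](C)(C)C)CC=C(C)C | intermediate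
6 | lithium (3R,5R)-2-methyl-3-(3-methylbut-2-en-1-yl)-5-(2-methyl-1,3-dioxolan-2-yl)cyclohex-1-en-1-olate | C1[C@H](C2(C)OCCO2)C[C@H](C(C)=C1O[Li])CC=C(C)C | intermediate
7 | (3R,5R)-2-hydroxy-2-methyl-3-(3-methylbut-2-en-1-yl)-5-(2-methyl-1,3-dioxolan-2-yl)cyclohexan-1-one (C2 epimers) | C1[C@H](C2(C)OCCO2)C[C@H](C(C)(O)C1=O)CC=C(C)C | intermediate
8 | methyl (3R,5R)-5-acetyl-8-methyl-3-(2-methyl-1,3-dioxolan-2-yl)non-7-enoate | COC(=O)C[C@H](C1(C)OCCO1)C[C@H](C(C)=O)CC=C(C)C | intermediate
9 | lithium enolate of 8 at the acetyl CH3 | COC(=O)C[C@H](C1(C)OCCO1)C[C@H](C(=C)O[Li])CC=C(C)C | intermediate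
10 | methyl (3R,5R)-8-methyl-3-(2-methyl-1,3-dioxolan-2-yl)-5-[1-(trifluoromethanesulfonyloxy)ethenyl]non-7-enoate | COC(=O)C[C@H](C1(C)OCCO1)C[C@H](C(=C)OS(=O)(=O)C(F)(F)F)CC=C(C)C | intermediate
11 | 1-[(5R,7R)-9-hydroxy-2-methyl-7-(2-methyl-1,3-dioxolan-2-yl)non-2-en-5-yl]ethenyl trifluoromethanesulfonate | OCC[C@H](C1(C)OCCO1)C[C@H](C(=C)OS(=O)(=O)C(F)(F)F)CC=C(C)C | intermediate
12 | 1-[(5R,7R)-9-iodo-2-methyl-7-(2-methyl-1,3-dioxolan-2-yl)non-2-en-5-yl]ethenyl trifluoromethanesulfonate | ICC[C@H](C1(C)OCCO1)C[C@H](C(=C)OS(=O)(=O)C(F)(F)F)CC=C(C)C | intermediate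
13 | 2-methylcyclopent-2-en-1-one | CC1=CCCC1=O | starting material
14 | dimethylaluminium (3S)-3-ethenyl-2-methylcyclopent-1-en-1-olate | C=C[C@H]1C(C)=C(O[Al](C)C)CC1 | intermediate
15 | {[(3S)-3-ethenyl-2-methylcyclopent-1-en-1-yl]oxy}trimethylsilane | C=C[C@H]1C(C)=C(O[Si](C)(C)C)CC1 | intermediate
16 | lithium (3S)-3-ethenyl-2-methylcyclopent-1-en-1-olate | C=C[C@H]1C(C)=C(O[Li])CC1 | intermediate
17 | 1-[(5R,7S)-9-[(1S,2S)-2-ethenyl-1-methyl-5-oxocyclopentyl]-2-methyl-7-(2-methyl-1,3-dioxolan-2-yl)non-2-en-5-yl]ethenyl trifluoromethanesulfonate | C=C[C@@H]1CCC(=O)[C@@]1(C)CC[C@H](C2(C)OCCO2)C[C@H](C(=C)OS(=O)(=O)C(F)(F)F)CC=C(C)C | intermediate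
18 | lithium enolate of 17 (toward the ring CH2) | C=C[C@@H]1CC=C(O[Li])[C@@]1(C)CC[C@H](C2(C)OCCO2)C[C@H](C(=C)OS(=O)(=O)C(F)(F)F)CC=C(C)C | intermediate
19 | α′-trifluoroacetyl derivative of 17 | C=C[C@@H]1CC(C(=O)C(F)(F)F)C(=O)[C@@]1(C)CC[C@H](C2(C)OCCO2)C[C@H](C(=C)OS(=O)(=O)C(F)(F)F)CC=C(C)C | intermediate
20 | 1-[(5R,7S)-9-[(1S,2S)-4-diazo-2-ethenyl-1-methyl-5-oxocyclopentyl]-2-methyl-7-(2-methyl-1,3-dioxolan-2-yl)non-2-en-5-yl]ethenyl trifluoromethanesulfonate | C=C[C@@H]1CC(=[N+]=[N-])C(=O)[C@@]1(C)CC[C@H](C2(C)OCCO2)C[C@H](C(=C)OS(=O)(=O)C(F)(F)F)CC=C(C)C | intermediate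
21 | cyclobutylidene ketene from 20 | C=C[C@@H]1CC(=C=O)[C@@]1(C)CC[C@H](C2(C)OCCO2)C[C@H](C(=C)OS(=O)(=O)C(F)(F)F)CC=C(C)C | intermediate
22 | methyl (1S,2S,3S)-3-ethenyl-2-methyl-2-[(3S,5R)-8-methyl-3-(2-methyl-1,3-dioxolan-2-yl)-5-[1-(trifluoromethanesulfonyloxy)ethenyl]non-7-en-1-yl]cyclobutane-1-carboxylate | C=C[C@@H]1C[C@H](C(=O)OC)[C@@]1(C)CC[C@H](C2(C)OCCO2)C[C@H](C(=C)OS(=O)(=O)C(F)(F)F)CC=C(C)C | intermediate
23 | B-alkyl-9-BBN from hydroboration of the vinyl group of 22 | C1CCC2CCCC1B2CC[C@@H]3C[C@H](C(=O)OC)[C@@]3(C)CC[C@H](C4(C)OCCO4)C[C@H](C(=C)OS(=O)(=O)C(F)(F)F)CC=C(C)C | intermediate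
24 | methyl (1R,5R,7S,10S,11S)-10-methyl-4-methylidene-5-(3-methylbut-2-en-1-yl)-7-(2-methyl-1,3-dioxolan-2-yl)bicyclo[8.2.0]dodecane-11-carboxylate | C=C1CC[C@@H]2C[C@H](C(=O)OC)[C@@]2(C)CC[C@H](C3(C)OCCO3)C[C@H]1CC=C(C)C | intermediate
25 | lithium enolate of the α-trimethylsilyl methyl ketone from 24 | C=C1CC[C@@H]2C[C@H](C(O[Li])=C[Si](C)(C)C)[C@@]2(C)CC[C@H](C3(C)OCCO3)C[C@H]1CC=C(C)C | intermediate
26 | 1-[(1R,5R,7S,10S,11S)-10-methyl-4-methylidene-5-(3-methylbut-2-en-1-yl)-7-(2-methyl-1,3-dioxolan-2-yl)bicyclo[8.2.0]dodecan-11-yl]ethan-1-one | C=C1CC[C@@H]2C[C@H](C(C)=O)[C@@]2(C)CC[C@H](C3(C)OCCO3)C[C@H]1CC=C(C)C | intermediate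
27 | 2-methyl-2-[(1S,4S,6R,10R,12R)-1-methyl-7-methylidene-6-(3-methylbut-2-en-1-yl)-12-(prop-1-en-2-yl)bicyclo[8.2.0]dodecan-4-yl]-1,3-dioxolane | C=C1CC[C@@H]2C[C@H](C(=C)C)[C@@]2(C)CC[C@H](C3(C)OCCO3)C[C@H]1CC=C(C)C | intermediate
28 | 1-[(1S,4S,6R,10R,12R)-1-methyl-7-methylidene-6-(3-methylbut-2-en-1-yl)-12-(prop-1-en-2-yl)bicyclo[8.2.0]dodecan-4-yl]ethan-1-one | C=C1CC[C@@H]2C[C@H](C(=C)C)[C@@]2(C)CC[C@H](C(C)=O)C[C@H]1CC=C(C)C | intermediate
29 | lithium enolate of 28 at the acetyl CH3 | C=C1CC[C@@H]2C[C@H](C(=C)C)[C@@]2(C)CC[C@H](C(=C)O[Li])C[C@H]1CC=C(C)C | intermediate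
30 | 1-[(1S,4S,6R,10R,12R)-1-methyl-7-methylidene-6-(3-methylbut-2-en-1-yl)-12-(prop-1-en-2-yl)bicyclo[8.2.0]dodecan-4-yl]ethenyl trifluoromethanesulfonate | C=C1CC[C@@H]2C[C@H](C(=C)C)[C@@]2(C)CC[C@H](C(=C)OS(=O)(=O)C(F)(F)F)C[C@H]1CC=C(C)C | intermediate
31 | methyl 2-[(1S,4S,6R,10R,12R)-1-methyl-7-methylidene-6-(3-methylbut-2-en-1-yl)-12-(prop-1-en-2-yl)bicyclo[8.2.0]dodecan-4-yl]prop-2-enoate | C=C1CC[C@@H]2C[C@H](C(=C)C)[C@@]2(C)CC[C@H](C(=C)C(=O)OC)C[C@H]1CC=C(C)C | target

## Step count and risks

Total step count: 18. Longest linear sequence: 17 (steps 1–8, then 10–18; step 9 is a one-step side branch).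

Steps most likely to fail:

**Step 13 (macrocyclization).** Closure of the ten-membered ring may be slower than intermolecular coupling, protodeboronation or reduction of the alkenyl-palladium species, so that oligomers or open-chain products form. The fallback closes the same C7–C8 bond by carbonyl addition instead of cross-coupling and sets out from 22. Hydroboration–oxidation of the vinyl group (9-BBN; NaBO3) should give the primary alcohol F1, and periodinane (DMP) oxidation the aldehyde F2. Intramolecular Nozaki–Hiyama–Kishi coupling of the enol triflate with the aldehyde (CrCl2, cat. NiCl2, DMSO/THF, high dilution) should give the macrocyclic allylic alcohol F3 as a mixture of carbinol epimers. Acylation with methyl chloroformate/pyridine gives the methyl carbonate F4. Pd(0)/PBu3 with ammonium formate then delivers hydride to the more substituted allyl terminus, which leaves the exocyclic methylene and returns to the route at 24.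

**Step 9 (asymmetric vinyl addition).** The catalyst may not discriminate the enone faces well enough, or methyl may transfer from aluminium in competition with vinyl. The fallback separates C–C bond formation from enolate trapping and sets out from 13. Rhodium(I)/chiral diene-catalysed asymmetric 1,4-addition of potassium vinyltrifluoroborate in aqueous dioxane should give (3S)-3-ethenyl-2-methylcyclopentan-1-one F5, whose C2 configuration is irrelevant. Thermodynamic silylation (TMSCl, NaI, Et3N, MeCN) should favour the tetrasubstituted enol ether and returns to the route at 15.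

**Step 12 (Wolff ring contraction).** Carbene-type side reactions (O–H insertion, attack on the nearby vinyl group) may compete with the 1,2-shift, or protonation of the ester enol may not be face-selective, so that C12 forms as a mixture. The fallback replaces the diazo ketone by a halide and sets out from 17. Silyl enol ether formation (LiHMDS, TMSCl) and bromination with NBS should give the α′-bromo ketone F6; the epimer with bromine cis to the C-methyl group is needed, and the two epimers can interconvert through the enol under HBr catalysis. NaOMe in MeOH at 0 °C then adds to the carbonyl group, and the quaternary carbon migrates to the bromine-bearing carbon with inversion (quasi-Favorskii, semibenzilic ring contraction). The C12 configuration then follows from the C–Br configuration and not from a protonation, and the route is rejoined at 22.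

Further compounds

F1 | step 13 | hydroxyethyl analogue of 22 (CH=CH2 replaced by CH2CH2OH) | OCC[C@@H]1C[C@H](C(=O)OC)[C@@]1(C)CC[C@H](C2(C)OCCO2)C[C@H](C(=C)OS(=O)(=O)C(F)(F)F)CC=C(C)C
F2 | step 13 | oxoethyl analogue of 22 (CH=CH2 replaced by CH2CHO) | O=CC[C@@H]1C[C@H](C(=O)OC)[C@@]1(C)CC[C@H](C2(C)OCCO2)C[C@H](C(=C)OS(=O)(=O)C(F)(F)F)CC=C(C)C
F3 | step 13 | 3-hydroxy derivative of 24 (allylic alcohol next to the exocyclic methylene, both C3 epimers) | C=C1C(O)C[C@@H]2C[C@H](C(=O)OC)[C@@]2(C)CC[C@H](C3(C)OCCO3)C[C@H]1CC=C(C)C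
F4 | step 13 | methyl carbonate of F3 | C=C1C(OC(=O)OC)C[C@@H]2C[C@H](C(=O)OC)[C@@]2(C)CC[C@H](C3(C)OCCO3)C[C@H]1CC=C(C)C
F5 | step 9 | (3S)-3-ethenyl-2-methylcyclopentan-1-one (C2 epimers) | C=C[C@H]1C(C)C(=O)CC1
F6 | step 12 | 1-[(5R,7S)-9-[(1S,2S,4S)-4-bromo-2-ethenyl-1-methyl-5-oxocyclopentyl]-2-methyl-7-(2-methyl-1,3-dioxolan-2-yl)non-2-en-5-yl]ethenyl trifluoromethanesulfonate | C=C[C@@H]1C[C@H](Br)C(=O)[C@@]1(C)CC[C@H](C2(C)OCCO2)C[C@H](C(=C)OS(=O)(=O)C(F)(F)F)CC=C(C)C
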